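**Retrosynthetic overview**
1. Feature: ring A (C4a–C5–C6–C7–C8–C8a) is a hydroquinone. O1 on C8a is para to the OH on C6, the OMe on C7 is next to C6, C5 and C8 carry H, and C4a carries the C4 carbonyl.
2. Ring C is cut at O1–C2. The C8a phenol adds to a β-methoxy enone that already holds C4, C3 (with ring B) and C2, and expels methoxide.
3. Ring A is cut at C8a–C4a and C5–C6. A 2-silyloxy-4-methoxyfuran (C8a, C8, C7, C6; its ring oxygen becomes the C6 hydroxyl) undergoes Diels–Alder addition to a terminal ynone (C4a, C5), and the oxygen bridge then opens with aromatisation.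
4. The ynone comes from 2,4,5-trimethoxyphenylacetic acid through the arylmalondialdehyde, O-methylation, ethynyl Grignard addition and oxidation. The furan comes from methyl tetronate.
5. Ring order: B is bought, A is built in the cycloaddition, C is closed in the last step.

Key step: step 6

Assumption: the target SMILES has no stereocentre and no stereogenic double bond, so the compound is achiral and the single-enantiomer request needs no stereocontrol. The only stereo-elements on the way are the enol ether geometry, one racemic carbinol and two bridgeheads, and all of them are erased before the target.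

Step 1
Reactants: 1 2,4,5-trimethoxyphenylacetic acid
Product: 4 2-(2,4,5-trimethoxyphenyl)malondialdehyde (enol form), via vinamidinium chloride 2 (not isolated), via dimethylaminoacrolein 3 (not isolated)
Conditions: POCl3 (3 equiv), DMF, 0 → 75 °C; then ice, aq NaOH, 85 °C; then HCl to pH 3, 0 °C
Reagents that add atoms: N,N-dimethylformamide CN(C)C=O (both formyl carbons); water O (both aldehyde oxygens)
Why: In this Vilsmeier–Haack–Arnold reaction the chloroiminium salt activates the acid and formylates the benzylic carbon twice with loss of CO2 to give the 2-aryl vinamidinium salt, hot aqueous base then hydrolyses both C–N termini, the method is established for methoxylated arylacetic acids, and the two free ring positions (C3 between two OMe groups, C6 beside the side chain) are hindered against ring formylation.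

Step 2
Reactants: 4 2-(2,4,5-trimethoxyphenyl)malondialdehyde
Product: 5 (E)-3-methoxy-2-(2,4,5-trimethoxyphenyl)prop-2-enal
Conditions: Me2SO4, K2CO3, DMF, rt
Reagents that add atoms: dimethyl sulfate COS(=O)(=O)OC
Why: O-alkylation of the fully enolised 1,3-dialdehyde (a vinylogous acid) with a hard methylating agent should give the vinylogous formate ester, the E isomer (OMe anti to CHO) is expected as the more stable one, and an E/Z mixture can be carried on because step 7 erases this geometry.

Step 3
Reactants: 5 (E)-3-methoxy-2-(2,4,5-trimethoxyphenyl)prop-2-enal; 6 ethynylmagnesium bromide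
Product: 7 (E)-5-methoxy-4-(2,4,5-trimethoxyphenyl)pent-4-en-1-yn-3-ol (racemic)
Conditions: HC≡CMgBr (0.5 M in THF, 1.3 equiv), THF, −40 → 0 °C; pH 7 phosphate buffer; used crude
Reagents that add atoms: none
Why: This is a 1,2-addition of an alkynyl Grignard reagent to an aldehyde, in which the β-methoxy donor disfavours conjugate attack, the new carbinol centre forms racemic and is removed in step 4, and the neutral quench protects the acid-labile γ-hydroxy enol ether.

Step 4
Reactants: 7 (E)-5-methoxy-4-(2,4,5-trimethoxyphenyl)pent-4-en-1-yn-3-ol
Product: 8 (E)-5-methoxy-4-(2,4,5-trimethoxyphenyl)pent-4-en-1-yn-3-one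
Conditions: activated MnO2 (excess), CH2Cl2, rt
Reagents that add atoms: none
Why: MnO2 oxidation of an alcohol that is both allylic and propargylic runs under neutral heterogeneous conditions, which should spare the enol ether, the terminal alkyne and the electron-rich arene.

Step 5
Reactants: 9 methyl tetronate (4-methoxyfuran-2(5H)-one)
Product: 10 tert-butyl[(4-methoxyfuran-2-yl)oxy]dimethylsilane
Conditions: TBSOTf, Et3N, CH2Cl2, 0 °C → rt; pentane extraction, used fresh
Reagents that add atoms: tert-butyldimethylsilyl triflate CC(C)(C)[Si](C)(C)OS(=O)(=O)C(F)(F)F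
Why: In this soft enolisation, O-silylation of the lactone carbonyl acidifies C5–H and Et3N removes it to give the aromatic furan, which is the standard preparation of 2-silyloxyfurans from butenolides and tetronates.

Step 6
Reactants: 8 (E)-5-methoxy-4-(2,4,5-trimethoxyphenyl)pent-4-en-1-yn-3-one; 10 tert-butyl[(4-methoxyfuran-2-yl)oxy]dimethylsilane
Product: 12 (E)-1-[2-(tert-butyldimethylsilyloxy)-5-hydroxy-4-methoxyphenyl]-3-methoxy-2-(2,4,5-trimethoxyphenyl)prop-2-en-1-one, via 7-oxanorbornadiene cycloadduct 11 (not isolated)
Conditions: 10 (1.5 equiv), PhMe, Ar, rt → 60 °C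
Reagents that add atoms: none
Why: This is a normal-electron-demand Diels–Alder reaction in which the doubly donor-substituted furan diene (C2=C3–C4=C5) adds across the carbonyl-activated C≡C of 8, either concertedly but very asynchronously or through a vinylogous Mukaiyama–Michael zwitterion that closes, joining furan C5 to the alkyne CH (C6–C5 of the target) and furan C2 to the acyl-bearing alkyne carbon (C8a–C4a). Cycloadduct 11 is a bridgehead ketal whose C1–O7 bond ionises with help from the silyloxy oxygen and, through C6=C5, from the methoxy group, so the bridge oxygen stays on C4 and loss of the C4 proton aromatises ring A to the hydroquinone monosilyl ether 12. The closest known reaction type is the cycloaddition and ring-opening aromatisation of 2-silyloxy- and 2-alkoxyfurans with acetylenic esters and ketones to 4-oxygenated phenols. Ring A is closed by an intermolecular [4+2] annulation (four furan carbons plus two alkyne carbons), and the two bridgehead stereocentres of racemic 11 vanish on aromatisation, so no stereocentre has to be controlled. The step needs regioselectivity that places the acyl group next to the silyloxy carbon, and the substrate secures it because furan C5, being both the vinylogous terminus of the silyl ketene acetal and the β-carbon of the C4 methoxy enol ether, is the most nucleophilic diene terminus and pairs with the unsubstituted, most electrophilic alkyne carbon. It also needs chemoselectivity for the alkyne over the C=C of 8, which is trisubstituted and deactivated by its β-methoxy donor, while silyl exchange between the two A-ring oxygens or extra silylation of the C6 hydroxyl by excess 10 would be harmless because step 7 removes all silicon.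

Step 7
Reactants: 12 (E)-1-[2-(tert-butyldimethylsilyloxy)-5-hydroxy-4-methoxyphenyl]-3-methoxy-2-(2,4,5-trimethoxyphenyl)prop-2-en-1-one
Product: 14 6-hydroxy-7-methoxy-3-(2,4,5-trimethoxyphenyl)-4H-chromen-4-one (target), via free 2-hydroxyaryl methoxyenone 13 (not isolated)
Conditions: TBAF (2.5 equiv), THF, Ar, 0 °C → rt; then 1 M HCl to pH 5
Reagents that add atoms: none
Why: Fluoride cleavage of the aryl silyl ether frees the C8a phenoxide, which should close ring C by 6-endo-trig oxa-Michael addition to C2 and E1cB loss of methoxide (the addition–elimination closure used for isoflavones from 2-hydroxyaryl enol ethers and enaminones), while the C6 phenoxide cannot reach C2 and is returned as the free hydroxyl on acidification.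

**Compound list**
1 | 2,4,5-trimethoxyphenylacetic acid | OC(=O)Cc1cc(OC)c(OC)cc1OC | starting material
2 | N-[3-(dimethylamino)-2-(2,4,5-trimethoxyphenyl)prop-2-enylidene]-N-methylmethanaminium chloride (delocalised vinamidinium, no fixed geometry, drawn as the chloride) | CN(C)C=C(C=[N+](C)C)c1cc(OC)c(OC)cc1OC.[Cl-] | intermediate
3 | (E)-3-(dimethylamino)-2-(2,4,5-trimethoxyphenyl)prop-2-enal | CN(C)/C=C(/C=O)c1cc(OC)c(OC)cc1OC | intermediate
4 | 2-(2,4,5-trimethoxyphenyl)malondialdehyde, enol form (fast tautomer exchange, no fixed geometry) | O=CC(=CO)c1cc(OC)c(OC)cc1OC | intermediate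
5 | (E)-3-methoxy-2-(2,4,5-trimethoxyphenyl)prop-2-enal | CO/C=C(/C=O)c1cc(OC)c(OC)cc1OC | intermediate
6 | ethynylmagnesium bromide | C#C[Mg]Br | starting material
7 | (E)-5-methoxy-4-(2,4,5-trimethoxyphenyl)pent-4-en-1-yn-3-ol, racemic at C3 | CO/C=C(/C(O)C#C)c1cc(OC)c(OC)cc1OC | intermediate
8 | (E)-5-methoxy-4-(2,4,5-trimethoxyphenyl)pent-4-en-1-yn-3-one | CO/C=C(/C(=O)C#C)c1cc(OC)c(OC)cc1OC | intermediate
9 | methyl tetronate (4-methoxyfuran-2(5H)-one) | COC1=CC(=O)OC1 | starting material
10 | tert-butyl[(4-methoxyfuran-2-yl)oxy]dimethylsilane | COc1coc(O[Si](C)(C)C(C)(C)C)c1 | intermediate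
11 | (E)-1-[1-(tert-butyldimethylsilyloxy)-5-methoxy-7-oxabicyclo[2.2.1]hepta-2,5-dien-2-yl]-3-methoxy-2-(2,4,5-trimethoxyphenyl)prop-2-en-1-one, racemic | CO/C=C(/C(=O)C1=CC2OC1(O[Si](C)(C)C(C)(C)C)C=C2OC)c1cc(OC)c(OC)cc1OC | intermediate
12 | (E)-1-[2-(tert-butyldimethylsilyloxy)-5-hydroxy-4-methoxyphenyl]-3-methoxy-2-(2,4,5-trimethoxyphenyl)prop-2-en-1-one | CO/C=C(/C(=O)c1cc(O)c(OC)cc1O[Si](C)(C)C(C)(C)C)c1cc(OC)c(OC)cc1OC | intermediate
13 | (E)-1-(2,5-dihydroxy-4-methoxyphenyl)-3-methoxy-2-(2,4,5-trimethoxyphenyl)prop-2-en-1-one (present as its phenoxide) | CO/C=C(/C(=O)c1cc(O)c(OC)cc1O)c1cc(OC)c(OC)cc1OC | intermediate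
14 | 6-hydroxy-7-methoxy-3-(2,4,5-trimethoxyphenyl)-4H-chromen-4-one | COc1cc2occ(-c3cc(OC)c(OC)cc3OC)c(=O)c2cc1O | target

Total step count: 7. Longest linear sequence: 6 (steps 1, 2, 3, 4, 6, 7).

**Steps most likely to fail**

Step 6. The first C–C bond (furan C5 to the alkyne terminus) may form without ring closure, and the zwitterion may then collapse by silyl transfer to a γ-substituted butenolide. The furan may also be protodesilylated by the phenol as it forms, so that the benzannulation stalls. The fallback buys ring A instead of building it. It sets out from 1 and comes back at 14. Acid 1 is heated with 2-methoxyhydroquinone (COc1cc(O)ccc1O) in BF3·OEt2. This Friedel–Crafts acylation is directed para to the methoxy group and ortho to a hydroxyl, and it gives 1-(2,5-dihydroxy-4-methoxyphenyl)-2-(2,4,5-trimethoxyphenyl)ethanone F1. DMF and MsCl are then added in the same BF3·OEt2 medium. A Vilsmeier-type formylation of the benzylic CH2 and cyclodehydration insert C2 and close ring C to give 14.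

Step 3. The enol ether may assist ionisation of the carbinol C–O bond during quench, concentration or storage. Allylic transposition and loss of methanol would follow, and little alcohol would reach the oxidation. The fallback never passes through a carbinol. It sets out from 1 and comes back at 8.
- Fischer esterification (MeOH, cat. H2SO4) gives methyl 2,4,5-trimethoxyphenylacetate F2.
- Claisen formylation (NaH, HCO2Me, THF) gives methyl 3-hydroxy-2-(2,4,5-trimethoxyphenyl)acrylate F3.
- O-methylation (Me2SO4, K2CO3, DMF) gives methyl (E)-3-methoxy-2-(2,4,5-trimethoxyphenyl)acrylate F4.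
- Saponification (LiOH, THF/H2O, then pH 4) gives (E)-3-methoxy-2-(2,4,5-trimethoxyphenyl)acrylic acid F5.
- Coupling with MeNHOMe·HCl (EDC, Et3N) gives the Weinreb amide (E)-N,3-dimethoxy-N-methyl-2-(2,4,5-trimethoxyphenyl)acrylamide F6.
- Treating F6 with 6 in THF gives 8. An inverse quench into cold aqueous NaHSO4 protonates the released amine before it can add to the ynone.

Step 1. The chloroiminium salt may attack the electron-rich ring, or the material may degrade at the temperature needed for decarboxylation and the second formylation. The fallback replaces the electrophilic reagent by a neutral aminomethylenation of an aldehyde. It sets out from 1 and comes back at 3. BH3·THF reduces 1 to 2-(2,4,5-trimethoxyphenyl)ethanol F7. Dess–Martin oxidation gives 2-(2,4,5-trimethoxyphenyl)acetaldehyde F8. Condensation of F8 with DMF dimethyl acetal (PhMe, 80 °C) gives 3. In this case 3 is isolated and hydrolysed with aqueous NaOH to 4, as in the second stage of step 1.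

**Further compounds**
F1 | step 6 | 1-(2,5-dihydroxy-4-methoxyphenyl)-2-(2,4,5-trimethoxyphenyl)ethanone | COc1cc(O)c(cc1O)C(=O)Cc1cc(OC)c(OC)cc1OC
F2 | step 3 | methyl 2,4,5-trimethoxyphenylacetate | COC(=O)Cc1cc(OC)c(OC)cc1OC
F3 | step 3 | methyl 3-hydroxy-2-(2,4,5-trimethoxyphenyl)acrylate | COC(=O)C(=CO)c1cc(OC)c(OC)cc1OC
F4 | step 3 | methyl (E)-3-methoxy-2-(2,4,5-trimethoxyphenyl)acrylate | CO/C=C(/C(=O)OC)c1cc(OC)c(OC)cc1OC
F5 | step 3 | (E)-3-methoxy-2-(2,4,5-trimethoxyphenyl)acrylic acid | CO/C=C(/C(=O)O)c1cc(OC)c(OC)cc1OC
F6 | step 3 | (E)-N,3-dimethoxy-N-methyl-2-(2,4,5-trimethoxyphenyl)acrylamide | CO/C=C(/C(=O)N(C)OC)c1cc(OC)c(OC)cc1OC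
F7 | step 1 | 2-(2,4,5-trimethoxyphenyl)ethanol | OCCc1cc(OC)c(OC)cc1OC
F8 | step 1 | 2-(2,4,5-trimethoxyphenyl)acetaldehyde | O=CCc1cc(OC)c(OC)cc1OC
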